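**Strategy.** Ring A, the oxolane (O1, C2–C5), is closed last by making the C4–C5 bond. C5 is a bare O–CH2 and C4 carries the benzylic carbon C7' of the catechol arm, so C5 maps onto an alkoxymethyl radical and C4–C7' onto an aryl-conjugated alkene. One tin-mediated 5-exo-trig cyclisation of an O,Se-acetal therefore forms the ring, the C4–C5 bond and the C4 stereocentre, the latter dictated by C2 and C3. The precursor is the (phenylselanyl)methyl ether of an anti homoallylic alcohol (from asymmetric allylboration of pivaloyl vanillin) bearing an (E)-3,4-bis(benzyloxy)styryl group. C7' is then oxidised and reduced to the (R)-carbinol.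

Key step: step 7

Atom labels: ring A = O1, C2 (guaiacyl), C3 (CH2OH arm), C4 (side chain), C5 (OCH2); C7' = carbinol carbon on C4. The target is (2S,3R,4S,7'R), all-trans on the ring.

Assumption: with aryl aldehydes the (R)-configured phosphoric acid is taken to direct the allyl group to the Re face, so the (S)-acid is specified for the required Si-face attack. The sense is to be checked on the derived MTPA esters; if it is opposite, the enantiomeric acid is used and nothing else changes.

**Step 1**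
Reactants: 1 vanillin
Product: 2 4-formyl-2-methoxyphenyl pivalate
Conditions: PivCl, Et3N, DMAP (cat.), CH2Cl2, 0 °C to rt
Reagents that add atoms: pivaloyl chloride CC(C)(C)C(Cl)=O
Why: DMAP-catalysed O-acylation of the phenol is fast and spares the aldehyde, and the hindered aryl ester both survives the later steps and deactivates this ring toward DDQ in step 8.

**Step 2**
Reactants: 3 (E)-4-(benzyloxy)but-2-en-1-ol; 4 bis(pinacolato)diboron
Product: 5 (E)-2-[4-(benzyloxy)but-2-en-1-yl]-4,4,5,5-tetramethyl-1,3,2-dioxaborolane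
Conditions: Pd(MeCN)4(BF4)2 (5 mol%), DMSO–MeOH (1:1), 40 °C
Reagents that add atoms: none
Why: Palladium-catalysed allylic borylation of a free allylic alcohol runs through an η3-allyl complex that is borylated at its unsubstituted terminus, which should give the linear (E)-allylboronate.

**Step 3**
Reactants: 2 4-formyl-2-methoxyphenyl pivalate; 5 (E)-allylboronate
Product: 7 4-[(1S,2R)-2-[(benzyloxy)methyl]-1-hydroxybut-3-en-1-yl]-2-methoxyphenyl pivalate, via pinacol borate ester 6 (not isolated)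
Conditions: (S)-3,3'-bis(2,4,6-triisopropylphenyl)-1,1'-binaphthyl-2,2'-diyl hydrogen phosphate [(S)-TRIP] (5 mol%), 4 Å MS, toluene, −30 °C; aq. NaHCO3 work-up
Reagents that add atoms: none
Why: Chiral Brønsted acid-catalysed allylboration proceeds through a closed chair transition state, so the (E)-boronate should give the anti adduct (fixing C3 relative to C2) while the (S)-acid directs the allyl group to the Si face of the aldehyde and sets C2 as S.

**Step 4**
Reactants: 7 anti homoallylic alcohol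
Product: 8 4-[(1S,2R)-2-[(benzyloxy)methyl]-1-(methoxymethoxy)but-3-en-1-yl]-2-methoxyphenyl pivalate
Conditions: MOMCl, i-Pr2NEt, CH2Cl2, 0 °C to rt
Reagents that add atoms: chloromethyl methyl ether COCCl
Why: O-alkylation with MOMCl under amine base (acetal formation) is mild enough for the aryl pivalate and installs the formaldehyde acetal carbon that becomes C5.

**Step 5**
Reactants: 8 MOM ether; 9 4-iodo-1,2-bis(benzyloxy)benzene
Product: 10 4-[(1S,2R,3E)-2-[(benzyloxy)methyl]-4-[3,4-bis(benzyloxy)phenyl]-1-(methoxymethoxy)but-3-en-1-yl]-2-methoxyphenyl pivalate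
Conditions: Pd(OAc)2 (5 mol%), n-Bu4NCl, NaHCO3, DMF, 70 °C
Reagents that add atoms: none
Why: The Heck reaction of an aryl iodide with a monosubstituted alkene arylates the terminal carbon, and β-hydride elimination toward the benzylic hydrogen should give the conjugated (E)-styrene without touching the allylic stereocentre.

**Step 6**
Reactants: 10 MOM-protected (E)-styrene
Product: 12 4-[(1S,2R,3E)-2-[(benzyloxy)methyl]-4-[3,4-bis(benzyloxy)phenyl]-1-[(phenylselanyl)methoxy]but-3-en-1-yl]-2-methoxyphenyl pivalate, via bromomethyl ether 11 (not isolated)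
Conditions: Me2BBr (1.2 equiv), CH2Cl2, −78 °C; then PhSeH, i-Pr2NEt, −78 to 0 °C
Reagents that add atoms: benzeneselenol [SeH]c1ccccc1
Why: Acetal exchange: dimethylboron bromide cleaves a MOM ether at its methoxy side at −78 °C to the α-bromo ether, which the selenol displaces by nucleophilic substitution, while benzyl ethers, the aryl methyl ether and the pivalate are inert at this temperature.

**Step 7**
Reactants: 12 (phenylselanyl)methyl ether
Product: 13 4-[(2S,3R,4S)-3-[(benzyloxy)methyl]-4-[3,4-bis(benzyloxy)benzyl]oxolan-2-yl]-2-methoxyphenyl pivalate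
Conditions: Bu3SnH (1.3 equiv) and AIBN (0.2 equiv) added by syringe pump, toluene (0.01 M), 90 °C
Reagents that add atoms: none
Why: The stannyl radical cleaves the weak C–Se bond of the O,Se-acetal to give the nucleophilic alkoxymethyl radical at C5, which adds to styrene carbon C4; the resulting C7' benzylic radical takes hydrogen from Bu3SnH and carries the chain. The closest known reaction type is the tin hydride-mediated radical cyclisation of alkoxymethyl radicals, generated from (phenylselanyl)methyl ethers of homoallylic alcohols, to 2,4-cis and 3,4-trans oxolanes. Ring A closes in the 5-exo-trig mode, favoured over 6-endo stereoelectronically and because only exo attack places the radical on the benzylic carbon. The one new stereocentre, C4, is controlled by C2 and C3: in the chair-like transition state the C2 aryl group, the C3 benzyloxymethyl group and the styryl unit are all pseudo-equatorial, which puts the C4 arm cis to the aryl group and trans to the C3 arm, and in the anti substrate the two preferences reinforce each other. The step needs cyclisation to outrun direct reduction of the C5 radical, which the activated styrene acceptor and slow addition of the stannane at high dilution should secure. The pivalate, benzyl ethers and arenes are inert to stannyl radicals.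

**Step 8**
Reactants: 13 all-trans oxolane
Product: 15 4-[(2S,3R,4S)-4-[3,4-bis(benzyloxy)benzoyl]-3-[(benzyloxy)methyl]oxolan-2-yl]-2-methoxyphenyl pivalate, via benzylic alcohol 14 (not isolated)
Conditions: DDQ (2.5 equiv), CH2Cl2–H2O (10:1), rt
Reagents that add atoms: water O
Why: DDQ benzylic oxidation: hydride is removed from the CH2 para to an alkoxy group of the dialkoxyarene, water captures the cation and the electron-rich benzylic alcohol is oxidised on to the aryl ketone, whereas the acyloxy-substituted guaiacyl ring and the plain benzyl ethers are too electron-poor to compete and the trans C3 arm cannot trap the cation.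

**Step 9**
Reactants: 15 aryl ketone
Product: 16 4-[(2S,3R,4S)-3-[(benzyloxy)methyl]-4-{(R)-[3,4-bis(benzyloxy)phenyl](hydroxy)methyl}oxolan-2-yl]-2-methoxyphenyl pivalate
Conditions: Zn(BH4)2, Et2O–CH2Cl2, −30 to 0 °C; H2O quench
Reagents that add atoms: none
Why: Chelation-controlled hydride reduction: zinc bridges the ketone oxygen and ring oxygen O1 (a β-alkoxy ketone) and hydride enters from the face opposite C3, which is also the face favoured by the open transition state with C3 as the large group, so the (R)-carbinol at C7' should predominate.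

**Step 10**
Reactants: 16 (R)-carbinol pivalate
Product: 17 4-[(2S,3R,4S)-3-[(benzyloxy)methyl]-4-{(R)-[3,4-bis(benzyloxy)phenyl](hydroxy)methyl}oxolan-2-yl]-2-methoxyphenol
Conditions: K2CO3, MeOH, rt
Reagents that add atoms: none
Why: Base-catalysed transesterification (methanolysis) cleaves the aryl ester because phenoxide is a good leaving group, and the benzyl ethers and both alcohols are unaffected.

**Step 11**
Reactants: 17 tribenzyl ether
Product: 18 4-{(R)-hydroxy[(3S,4R,5S)-4-(hydroxymethyl)-5-(4-hydroxy-3-methoxyphenyl)oxolan-3-yl]methyl}benzene-1,2-diol (target)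
Conditions: H2 (1 atm), 10% Pd/C, EtOAc–MeOH, rt, stopped after uptake of three equivalents
Reagents that add atoms: none
Why: Catalytic hydrogenolysis of O-benzyl groups under neutral conditions is faster than cleavage of the C7'–OH and C2–O1 benzylic bonds, so the three ethers should be removed with all four stereocentres untouched.

**Compound list**
1 | vanillin | COc1cc(C=O)ccc1O | starting material
2 | 4-formyl-2-methoxyphenyl pivalate | COc1cc(C=O)ccc1OC(=O)C(C)(C)C | intermediate
3 | (E)-4-(benzyloxy)but-2-en-1-ol | OC/C=C/COCc1ccccc1 | starting material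
4 | bis(pinacolato)diboron | CC1(C)OB(OC1(C)C)B1OC(C)(C)C(C)(C)O1 | starting material
5 | (E)-2-[4-(benzyloxy)but-2-en-1-yl]-4,4,5,5-tetramethyl-1,3,2-dioxaborolane | CC1(C)OB(C/C=C/COCc2ccccc2)OC1(C)C | intermediate
6 | 2-{[(1S,2R)-2-[(benzyloxy)methyl]-1-[3-methoxy-4-(pivaloyloxy)phenyl]but-3-en-1-yl]oxy}-4,4,5,5-tetramethyl-1,3,2-dioxaborolane | COc1cc([C@@H](OB2OC(C)(C)C(C)(C)O2)[C@@H](COCc2ccccc2)C=C)ccc1OC(=O)C(C)(C)C | intermediate
7 | 4-[(1S,2R)-2-[(benzyloxy)methyl]-1-hydroxybut-3-en-1-yl]-2-methoxyphenyl pivalate | COc1cc([C@@H](O)[C@@H](COCc2ccccc2)C=C)ccc1OC(=O)C(C)(C)C | intermediate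
8 | 4-[(1S,2R)-2-[(benzyloxy)methyl]-1-(methoxymethoxy)but-3-en-1-yl]-2-methoxyphenyl pivalate | COc1cc([C@@H](OCOC)[C@@H](COCc2ccccc2)C=C)ccc1OC(=O)C(C)(C)C | intermediate
9 | 4-iodo-1,2-bis(benzyloxy)benzene | Ic1ccc(OCc2ccccc2)c(OCc2ccccc2)c1 | starting material
10 | 4-[(1S,2R,3E)-2-[(benzyloxy)methyl]-4-[3,4-bis(benzyloxy)phenyl]-1-(methoxymethoxy)but-3-en-1-yl]-2-methoxyphenyl pivalate | COc1cc([C@@H](OCOC)[C@@H](COCc2ccccc2)/C=C/c2ccc(OCc3ccccc3)c(OCc3ccccc3)c2)ccc1OC(=O)C(C)(C)C | intermediate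
11 | 4-[(1S,2R,3E)-2-[(benzyloxy)methyl]-4-[3,4-bis(benzyloxy)phenyl]-1-(bromomethoxy)but-3-en-1-yl]-2-methoxyphenyl pivalate | COc1cc([C@@H](OCBr)[C@@H](COCc2ccccc2)/C=C/c2ccc(OCc3ccccc3)c(OCc3ccccc3)c2)ccc1OC(=O)C(C)(C)C | intermediate
12 | 4-[(1S,2R,3E)-2-[(benzyloxy)methyl]-4-[3,4-bis(benzyloxy)phenyl]-1-[(phenylselanyl)methoxy]but-3-en-1-yl]-2-methoxyphenyl pivalate | COc1cc([C@@H](OC[Se]c2ccccc2)[C@@H](COCc2ccccc2)/C=C/c2ccc(OCc3ccccc3)c(OCc3ccccc3)c2)ccc1OC(=O)C(C)(C)C | intermediate
13 | 4-[(2S,3R,4S)-3-[(benzyloxy)methyl]-4-[3,4-bis(benzyloxy)benzyl]oxolan-2-yl]-2-methoxyphenyl pivalate | COc1cc([C@H]2OC[C@@H](Cc3ccc(OCc4ccccc4)c(OCc4ccccc4)c3)[C@@H]2COCc2ccccc2)ccc1OC(=O)C(C)(C)C | intermediate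
14 | 4-[(2S,3R,4S)-3-[(benzyloxy)methyl]-4-{[3,4-bis(benzyloxy)phenyl](hydroxy)methyl}oxolan-2-yl]-2-methoxyphenyl pivalate (C7' epimers) | COc1cc([C@H]2OC[C@@H](C(O)c3ccc(OCc4ccccc4)c(OCc4ccccc4)c3)[C@@H]2COCc2ccccc2)ccc1OC(=O)C(C)(C)C | intermediate
15 | 4-[(2S,3R,4S)-4-[3,4-bis(benzyloxy)benzoyl]-3-[(benzyloxy)methyl]oxolan-2-yl]-2-methoxyphenyl pivalate | COc1cc([C@H]2OC[C@@H](C(=O)c3ccc(OCc4ccccc4)c(OCc4ccccc4)c3)[C@@H]2COCc2ccccc2)ccc1OC(=O)C(C)(C)C | intermediate
16 | 4-[(2S,3R,4S)-3-[(benzyloxy)methyl]-4-{(R)-[3,4-bis(benzyloxy)phenyl](hydroxy)methyl}oxolan-2-yl]-2-methoxyphenyl pivalate | COc1cc([C@H]2OC[C@@H]([C@@H](O)c3ccc(OCc4ccccc4)c(OCc4ccccc4)c3)[C@@H]2COCc2ccccc2)ccc1OC(=O)C(C)(C)C | intermediate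
17 | 4-[(2S,3R,4S)-3-[(benzyloxy)methyl]-4-{(R)-[3,4-bis(benzyloxy)phenyl](hydroxy)methyl}oxolan-2-yl]-2-methoxyphenol | COc1cc([C@H]2OC[C@@H]([C@@H](O)c3ccc(OCc4ccccc4)c(OCc4ccccc4)c3)[C@@H]2COCc2ccccc2)ccc1O | intermediate
18 | 4-{(R)-hydroxy[(3S,4R,5S)-4-(hydroxymethyl)-5-(4-hydroxy-3-methoxyphenyl)oxolan-3-yl]methyl}benzene-1,2-diol (CNP0197133.1) | COc1cc([C@H]2OC[C@@H]([C@@H](O)c3ccc(O)c(O)c3)[C@@H]2CO)ccc1O | target

**Totals.** 11 steps in all; longest linear sequence 10 steps (1 → 2 → 7 → … → 18, or equally 3 → 5 → 7 → … → 18).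

**Steps most likely to fail**

Step 7. What may go wrong: premature hydrogen transfer from the stannane to the C5 radical before ring closure, or insufficient facial discrimination at C4. The fallback builds C4 by an ionic route on a lactone; it sets out from 7 and comes back at 13. Hydroboration–oxidation of the vinyl group of 7 (9-BBN, THF; NaBO3·4H2O) should give the 1,4-diol 4-[(1S,2R)-2-[(benzyloxy)methyl]-1,4-dihydroxybutyl]-2-methoxyphenyl pivalate F1. Oxidative lactonisation (TEMPO, PhI(OAc)2, CH2Cl2) should give the trans lactone 4-[(2S,3R)-3-[(benzyloxy)methyl]-5-oxooxolan-2-yl]-2-methoxyphenyl pivalate F2. Deprotonation with LiN(SiMe3)2 at −78 °C and alkylation with 3,4-bis(benzyloxy)benzyl bromide, which enters anti to the C3 arm, should give the all-trans lactone 4-[(2S,3R,4S)-3-[(benzyloxy)methyl]-4-[3,4-bis(benzyloxy)benzyl]-5-oxooxolan-2-yl]-2-methoxyphenyl pivalate F3. Reduction with i-Bu2AlH at −78 °C should give the lactol 4-[(2S,3R,4S)-3-[(benzyloxy)methyl]-4-[3,4-bis(benzyloxy)benzyl]-5-hydroxyoxolan-2-yl]-2-methoxyphenyl pivalate F4, and Et3SiH with BF3·OEt2 at −78 °C should reduce its oxocarbenium ion to 13. Any phenol released by the aluminium hydride is re-acylated with pivaloyl chloride.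

Step 8. What may go wrong: hydride abstraction at another benzylic site (an O-benzyl CH2 or C2–H), or arrest at a partly oxidised stage. In the fallback the C7' oxygen is installed before ring closure and the C4–C5 bond is made by a polar reaction; it sets out from 10 and comes back at 15. Benzylic-selective rhodium-catalysed hydroboration–oxidation of the styrene (catecholborane, [Rh(cod)2]BF4, 1,4-bis(diphenylphosphino)butane, THF; NaBO3·4H2O) should give the benzylic alcohol 4-[(1S,2R)-2-[(benzyloxy)methyl]-4-[3,4-bis(benzyloxy)phenyl]-4-hydroxy-1-(methoxymethoxy)butyl]-2-methoxyphenyl pivalate F5 as C7' epimers. Dess–Martin periodinane should give the aryl ketone 4-[(1S,2R)-2-[(benzyloxy)methyl]-4-[3,4-bis(benzyloxy)phenyl]-1-(methoxymethoxy)-4-oxobutyl]-2-methoxyphenyl pivalate F6. TBSOTf and Et3N should give the (Z)-silyl enol ether 4-[(1S,2R,3Z)-2-[(benzyloxy)methyl]-4-[3,4-bis(benzyloxy)phenyl]-4-[(tert-butyldimethylsilyl)oxy]-1-(methoxymethoxy)but-3-en-1-yl]-2-methoxyphenyl pivalate F7. TMSOTf in CH2Cl2 at −78 °C should then ionise the MOM acetal to an oxocarbenium ion that the enol silane captures (intramolecular Mukaiyama-type addition), giving 15. C4, now α to the ketone, can equilibrate to the all-trans arrangement.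

Step 6. What may go wrong: Lewis acid-induced cationic (Prins-type) closure of the bromomethyl ether onto the electron-rich styrene, or partial benzyl ether cleavage, before the selenol is added. In the fallback the acetal exchange is done while the alkene is still a plain vinyl group and the arene is attached afterwards; it sets out from 8 and comes back at 12. Me2BBr (CH2Cl2, −78 °C) should convert 8 into the bromomethyl ether 4-[(1S,2R)-2-[(benzyloxy)methyl]-1-(bromomethoxy)but-3-en-1-yl]-2-methoxyphenyl pivalate F8, which PhSeH and i-Pr2NEt should turn into the O,Se-acetal 4-[(1S,2R)-2-[(benzyloxy)methyl]-1-[(phenylselanyl)methoxy]but-3-en-1-yl]-2-methoxyphenyl pivalate F9. A phosphine-ligated Heck reaction of F9 with 9 (Pd(OAc)2, P(o-tol)3, Et3N, DMF, 80 °C) should then give 12; the alkyl phenyl selenide is expected to act only as a weak spectator ligand toward palladium.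

**Further compounds**
F1 | step 7 | 4-[(1S,2R)-2-[(benzyloxy)methyl]-1,4-dihydroxybutyl]-2-methoxyphenyl pivalate | COc1cc([C@@H](O)[C@@H](COCc2ccccc2)CCO)ccc1OC(=O)C(C)(C)C
F2 | step 7 | 4-[(2S,3R)-3-[(benzyloxy)methyl]-5-oxooxolan-2-yl]-2-methoxyphenyl pivalate | COc1cc([C@H]2OC(=O)C[C@@H]2COCc2ccccc2)ccc1OC(=O)C(C)(C)C
F3 | step 7 | 4-[(2S,3R,4S)-3-[(benzyloxy)methyl]-4-[3,4-bis(benzyloxy)benzyl]-5-oxooxolan-2-yl]-2-methoxyphenyl pivalate | COc1cc([C@H]2OC(=O)[C@@H](Cc3ccc(OCc4ccccc4)c(OCc4ccccc4)c3)[C@@H]2COCc2ccccc2)ccc1OC(=O)C(C)(C)C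
F4 | step 7 | 4-[(2S,3R,4S)-3-[(benzyloxy)methyl]-4-[3,4-bis(benzyloxy)benzyl]-5-hydroxyoxolan-2-yl]-2-methoxyphenyl pivalate (anomers) | COc1cc([C@H]2OC(O)[C@@H](Cc3ccc(OCc4ccccc4)c(OCc4ccccc4)c3)[C@@H]2COCc2ccccc2)ccc1OC(=O)C(C)(C)C
F5 | step 8 | 4-[(1S,2R)-2-[(benzyloxy)methyl]-4-[3,4-bis(benzyloxy)phenyl]-4-hydroxy-1-(methoxymethoxy)butyl]-2-methoxyphenyl pivalate (C4 epimers) | COc1cc([C@@H](OCOC)[C@@H](COCc2ccccc2)CC(O)c2ccc(OCc3ccccc3)c(OCc3ccccc3)c2)ccc1OC(=O)C(C)(C)C
F6 | step 8 | 4-[(1S,2R)-2-[(benzyloxy)methyl]-4-[3,4-bis(benzyloxy)phenyl]-1-(methoxymethoxy)-4-oxobutyl]-2-methoxyphenyl pivalate | COc1cc([C@@H](OCOC)[C@@H](COCc2ccccc2)CC(=O)c2ccc(OCc3ccccc3)c(OCc3ccccc3)c2)ccc1OC(=O)C(C)(C)C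
F7 | step 8 | 4-[(1S,2R,3Z)-2-[(benzyloxy)methyl]-4-[3,4-bis(benzyloxy)phenyl]-4-[(tert-butyldimethylsilyl)oxy]-1-(methoxymethoxy)but-3-en-1-yl]-2-methoxyphenyl pivalate | COc1cc([C@@H](OCOC)[C@@H](COCc2ccccc2)/C=C(\O[Si](C)(C)C(C)(C)C)c2ccc(OCc3ccccc3)c(OCc3ccccc3)c2)ccc1OC(=O)C(C)(C)C
F8 | step 6 | 4-[(1S,2R)-2-[(benzyloxy)methyl]-1-(bromomethoxy)but-3-en-1-yl]-2-methoxyphenyl pivalate | COc1cc([C@@H](OCBr)[C@@H](COCc2ccccc2)C=C)ccc1OC(=O)C(C)(C)C
F9 | step 6 | 4-[(1S,2R)-2-[(benzyloxy)methyl]-1-[(phenylselanyl)methoxy]but-3-en-1-yl]-2-methoxyphenyl pivalate | COc1cc([C@@H](OC[Se]c2ccccc2)[C@@H](COCc2ccccc2)C=C)ccc1OC(=O)C(C)(C)C
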